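**Strategy.** The chromanone ring (O1–C2–C3–C4–C4a–C8a) is disconnected at C3: excising C3 leaves a racemic 2-aryl-2-(iodomethyl)benzofuran-3(2H)-one, assembled from two prenylated arenes by ketone α-arylation and iodomethylation. In the key step a flavin-dependent ene-reductase under visible light cleaves the C–I bond. The primary radical undergoes a Dowd–Beckwith 1,2-acyl shift that inserts the CH2 between C2 and the C4 carbonyl, turning the five-membered furanone into the six-membered pyranone. The enzyme then delivers a hydrogen atom to one face of the planar C2 radical. The step exploits that C2 is benzylic and α-oxygenated, so the radical ends there, and it sets the only stereocentre enantioconvergently.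

Key step: step 11

Remark: the target SMILES is read as the (2S)-flavanone; carbonate 2 is prepared in step 1 because its commercial supply is uncertain.

Step 1
Reactants: 1 2-methylbut-3-en-2-ol
Product: 2 tert-butyl 2-methylbut-3-en-2-yl carbonate
Conditions: n-BuLi, THF, −78 °C; then Boc2O, −78 °C → rt
Reagents that add atoms: di-tert-butyl dicarbonate CC(C)(C)OC(=O)OC(=O)OC(C)(C)C
Why: O-acylation of the lithium alkoxide of the tertiary allylic alcohol with Boc2O should give the mixed carbonate that serves as π-allyl precursor in steps 2 and 5.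

Step 2
Reactants: 3 6-hydroxybenzofuran-3(2H)-one, 2 tert-butyl 2-methylbut-3-en-2-yl carbonate
Product: 4 6-[(2-methylbut-3-en-2-yl)oxy]benzofuran-3(2H)-one
Conditions: Pd(PPh3)4 (cat.), THF, 0 °C
Reagents that add atoms: none
Why: Tsuji–Trost O-allylation: Pd(0) ionises the tertiary allylic carbonate with loss of CO2, and the phenoxide (far more acidic than the C2 methylene) should attack the substituted terminus of the π-allyl complex under kinetic control to give the 1,1-dimethylallyl ether.

Step 3
Reactants: 4 6-[(2-methylbut-3-en-2-yl)oxy]benzofuran-3(2H)-one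
Product: 6 6-hydroxy-7-(3-methylbut-2-en-1-yl)benzofuran-3(2H)-one, via ortho-dienone 5 (not isolated)
Conditions: PhNEt2, 130 °C
Reagents that add atoms: none
Why: Aromatic Claisen rearrangement ([3,3]-sigmatropic): the allyl unit should move with inversion to C7, the ortho position between the two ring oxygens that is favoured by bond fixation as in 7-allyloxycoumarins, and ortho-dienone 5 enolises to the phenol carrying a linear prenyl group.

Step 4
Reactants: 6 6-hydroxy-7-(3-methylbut-2-en-1-yl)benzofuran-3(2H)-one
Product: 7 6-(methoxymethoxy)-7-(3-methylbut-2-en-1-yl)benzofuran-3(2H)-one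
Conditions: MOMCl, i-Pr2NEt, CH2Cl2, 0 °C → rt
Reagents that add atoms: chloromethyl methyl ether COCCl
Why: Williamson-type O-alkylation of the phenol with the α-chloro ether gives the MOM acetal, which is stable to the strong bases of steps 9 and 10 and removable at the end with dilute acid.

Step 5
Reactants: 8 5-bromo-2-hydroxybenzaldehyde, 2 tert-butyl 2-methylbut-3-en-2-yl carbonate
Product: 9 5-bromo-2-[(2-methylbut-3-en-2-yl)oxy]benzaldehyde
Conditions: Pd(PPh3)4 (cat.), THF, 0 °C → rt
Reagents that add atoms: none
Why: Tsuji–Trost O-allylation as in step 2; at this temperature π-allyl formation from the carbonate should be much faster than oxidative addition of Pd(0)/PPh3 into the aryl bromide.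

Step 6
Reactants: 9 5-bromo-2-[(2-methylbut-3-en-2-yl)oxy]benzaldehyde
Product: 11 5-bromo-2-hydroxy-3-(3-methylbut-2-en-1-yl)benzaldehyde, via ortho-dienone 10 (not isolated)
Conditions: PhNEt2, 140 °C
Reagents that add atoms: none
Why: Aromatic Claisen rearrangement ([3,3]-sigmatropic) to C3, the only free ortho position, followed by enolisation of ortho-dienone 10, should install the linear prenyl group next to the phenol.

Step 7
Reactants: 11 5-bromo-2-hydroxy-3-(3-methylbut-2-en-1-yl)benzaldehyde
Product: 13 5-bromo-3-(3-methylbut-2-en-1-yl)benzene-1,2-diol, via aryl formate 12 (not isolated)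
Conditions: 30% H2O2, NaOH aq., THF, 0 °C → rt, N2; then dil. HCl to pH 4
Reagents that add atoms: hydrogen peroxide OO
Why: Dakin oxidation: the hydroperoxide adduct of the ortho-hydroxy aldehyde rearranges by aryl migration to formate 12, which is saponified in the same flask to the catechol, while the unactivated trisubstituted alkene is inert to alkaline peroxide.

Step 8
Reactants: 13 5-bromo-3-(3-methylbut-2-en-1-yl)benzene-1,2-diol
Product: 14 5-bromo-1,2-bis(methoxymethoxy)-3-(3-methylbut-2-en-1-yl)benzene
Conditions: MOMCl (excess), i-Pr2NEt, CH2Cl2, 0 °C → rt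
Reagents that add atoms: chloromethyl methyl ether COCCl
Why: Double Williamson-type O-alkylation protects the air-sensitive catechol as its bis-MOM ether, which tolerates the palladium/alkoxide conditions of step 9.

Step 9
Reactants: 7 6-(methoxymethoxy)-7-(3-methylbut-2-en-1-yl)benzofuran-3(2H)-one, 14 5-bromo-1,2-bis(methoxymethoxy)-3-(3-methylbut-2-en-1-yl)benzene
Product: 15 racemic 2-[3,4-bis(methoxymethoxy)-5-(3-methylbut-2-en-1-yl)phenyl]-6-(methoxymethoxy)-7-(3-methylbut-2-en-1-yl)benzofuran-3(2H)-one
Conditions: Pd2(dba)3 (cat.), XPhos, NaOtBu, toluene, 70 °C; aq. NH4Cl work-up under N2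
Reagents that add atoms: none
Why: Palladium-catalysed α-arylation of a ketone enolate (Buchwald–Hartwig type): the sodium enolate of the benzofuranone couples with the aryl bromide at C2, and the bulky biaryl phosphine together with the stabilised, hindered product enolate should hold the reaction at monoarylation.

Step 10
Reactants: 15 racemic 2-[3,4-bis(methoxymethoxy)-5-(3-methylbut-2-en-1-yl)phenyl]-6-(methoxymethoxy)-7-(3-methylbut-2-en-1-yl)benzofuran-3(2H)-one
Product: 16 racemic 2-[3,4-bis(methoxymethoxy)-5-(3-methylbut-2-en-1-yl)phenyl]-2-(iodomethyl)-6-(methoxymethoxy)-7-(3-methylbut-2-en-1-yl)benzofuran-3(2H)-one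
Conditions: NaH, CH2I2 (10 equiv), THF–DMF, 0 °C → rt
Reagents that add atoms: diiodomethane ICI
Why: C-Alkylation of the soft 2-aryl enolate with excess diiodomethane, the standard entry to Dowd–Beckwith substrates, should create the quaternary C2 carrying a neopentyl iodide that has no α-hydrogen left and cannot eliminate.

Step 11
Reactants: 16 racemic 2-[3,4-bis(methoxymethoxy)-5-(3-methylbut-2-en-1-yl)phenyl]-2-(iodomethyl)-6-(methoxymethoxy)-7-(3-methylbut-2-en-1-yl)benzofuran-3(2H)-one
Product: 20 (2S)-2-[3,4-bis(methoxymethoxy)-5-(3-methylbut-2-en-1-yl)phenyl]-7-(methoxymethoxy)-8-(3-methylbut-2-en-1-yl)chroman-4-one, via primary alkyl radical 17 (not isolated), via cyclopropyloxy radical 18 (not isolated), via benzylic C2 radical 19 (not isolated)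
Conditions: flavin-dependent ene-reductase (Old Yellow Enzyme family, variant chosen from a panel for the (2S) product), NADP+ (cat.), glucose dehydrogenase, D-glucose, KPi buffer pH 7.5/DMSO, cyan LEDs, N2, 25 °C
Reagents that add atoms: none
Why: Proposed new method: photoexcitation of the enzyme-bound charge-transfer complex between the flavin hydroquinone and the alkyl iodide transfers one electron, iodide leaves, and primary radical 17 closes 3-exo-trig onto the furanone carbonyl to give cyclopropyloxy radical 18, whose β-scission of the old C2–C(=O) bond (a 1,2-acyl shift) gives ring-expanded radical 19, which takes a hydrogen atom from N5–H of the flavin semiquinone. The closest known reaction types are the tin-hydride Dowd–Beckwith one-carbon ring expansion of α-(halomethyl) ketones and the photoenzymatic ene-reductase dehalogenations and radical cyclisations of alkyl iodides that end in enantioselective hydrogen-atom transfer to benzylic radicals; their combination has not been shown. No ring is closed for good: the transient cyclopropane forms 3-exo-trig and opens at once, so the pyranone O1–C2–C3–C4–C4a–C8a arises from the furanone by insertion of the CH2 between C2 and the carbonyl carbon. The C2 stereocentre is controlled by the enzyme, which should hold radical 19 over the flavin so that hydrogen reaches one face only, and both enantiomers of 16 should converge on the (2S) product because 19 is planar at C2. The step needs the 1,2-acyl shift to beat the 1,2-aryl (neophyl) shift and the premature reduction of 17, which the fast attack on the aryl ketone and the benzylic, α-oxygenated stabilisation of 19 should secure.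

Step 12
Reactants: 20 (2S)-2-[3,4-bis(methoxymethoxy)-5-(3-methylbut-2-en-1-yl)phenyl]-7-(methoxymethoxy)-8-(3-methylbut-2-en-1-yl)chroman-4-one
Product: 21 (2S)-2-[3,4-dihydroxy-5-(3-methylbut-2-en-1-yl)phenyl]-7-hydroxy-8-(3-methylbut-2-en-1-yl)chroman-4-one (CNP0315050.1)
Conditions: 3 M HCl, MeOH, 40 °C
Reagents that add atoms: none
Why: Acid-catalysed acetal exchange with methanol removes the three MOM groups as dimethoxymethane under conditions mild enough to leave the prenyl groups and the ketone untouched, and C2 is not epimerised because it is not enolisable and ring opening needs base.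

**Compound list**

1 | 2-methylbut-3-en-2-ol | C=CC(C)(C)O | starting material
2 | tert-butyl 2-methylbut-3-en-2-yl carbonate | C=CC(C)(C)OC(=O)OC(C)(C)C | intermediate
3 | 6-hydroxybenzofuran-3(2H)-one | O=C1COc2cc(O)ccc21 | starting material
4 | 6-[(2-methylbut-3-en-2-yl)oxy]benzofuran-3(2H)-one | O=C1COc2cc(OC(C)(C)C=C)ccc21 | intermediate
5 | ortho-dienone, racemic 7-(3-methylbut-2-en-1-yl)benzofuran-3,6(2H,7H)-dione (not isolated) | O=C1COC2=C1C=CC(=O)C2CC=C(C)C | intermediate
6 | 6-hydroxy-7-(3-methylbut-2-en-1-yl)benzofuran-3(2H)-one | O=C1COc2c(CC=C(C)C)c(O)ccc21 | intermediate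
7 | 6-(methoxymethoxy)-7-(3-methylbut-2-en-1-yl)benzofuran-3(2H)-one | O=C1COc2c(CC=C(C)C)c(OCOC)ccc21 | intermediate
8 | 5-bromo-2-hydroxybenzaldehyde | O=Cc1cc(Br)ccc1O | starting material
9 | 5-bromo-2-[(2-methylbut-3-en-2-yl)oxy]benzaldehyde | O=Cc1cc(Br)ccc1OC(C)(C)C=C | intermediate
10 | ortho-dienone, racemic 3-bromo-5-(3-methylbut-2-en-1-yl)-6-oxocyclohexa-1,3-diene-1-carbaldehyde (not isolated) | O=CC1=CC(Br)=CC(CC=C(C)C)C1=O | intermediate
11 | 5-bromo-2-hydroxy-3-(3-methylbut-2-en-1-yl)benzaldehyde | O=Cc1cc(Br)cc(CC=C(C)C)c1O | intermediate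
12 | aryl formate, 5-bromo-2-hydroxy-3-(3-methylbut-2-en-1-yl)phenyl formate (not isolated) | O=COc1cc(Br)cc(CC=C(C)C)c1O | intermediate
13 | 5-bromo-3-(3-methylbut-2-en-1-yl)benzene-1,2-diol | Oc1cc(Br)cc(CC=C(C)C)c1O | intermediate
14 | 5-bromo-1,2-bis(methoxymethoxy)-3-(3-methylbut-2-en-1-yl)benzene | COCOc1cc(Br)cc(CC=C(C)C)c1OCOC | intermediate
15 | racemic 2-[3,4-bis(methoxymethoxy)-5-(3-methylbut-2-en-1-yl)phenyl]-6-(methoxymethoxy)-7-(3-methylbut-2-en-1-yl)benzofuran-3(2H)-one (keto tautomer) | COCOc1ccc2C(=O)C(Oc2c1CC=C(C)C)c1cc(CC=C(C)C)c(OCOC)c(OCOC)c1 | intermediate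
16 | racemic 2-[3,4-bis(methoxymethoxy)-5-(3-methylbut-2-en-1-yl)phenyl]-2-(iodomethyl)-6-(methoxymethoxy)-7-(3-methylbut-2-en-1-yl)benzofuran-3(2H)-one | COCOc1ccc2C(=O)C(CI)(Oc2c1CC=C(C)C)c1cc(CC=C(C)C)c(OCOC)c(OCOC)c1 | intermediate
17 | primary alkyl radical, 16 with CH2• in place of CH2I (not isolated) | COCOc1ccc2C(=O)C([CH2])(Oc2c1CC=C(C)C)c1cc(CC=C(C)C)c(OCOC)c(OCOC)c1 | intermediate
18 | cyclopropyloxy radical, cyclopropane fused across C2 and the former carbonyl carbon, which carries O• (not isolated) | COCOc1ccc2c(c1CC=C(C)C)OC1(c3cc(CC=C(C)C)c(OCOC)c(OCOC)c3)CC21[O] | intermediate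
19 | benzylic C2 radical of the ring-expanded chroman-4-one (not isolated) | COCOc1ccc2C(=O)C[C](Oc2c1CC=C(C)C)c1cc(CC=C(C)C)c(OCOC)c(OCOC)c1 | intermediate
20 | (2S)-2-[3,4-bis(methoxymethoxy)-5-(3-methylbut-2-en-1-yl)phenyl]-7-(methoxymethoxy)-8-(3-methylbut-2-en-1-yl)chroman-4-one | CC(C)=CCc1cc([C@@H]2CC(=O)c3ccc(OCOC)c(CC=C(C)C)c3O2)cc(OCOC)c1OCOC | intermediate
21 | (2S)-2-[3,4-dihydroxy-5-(3-methylbut-2-en-1-yl)phenyl]-7-hydroxy-8-(3-methylbut-2-en-1-yl)chroman-4-one (CNP0315050.1) | CC(C)=CCc1cc([C@@H]2CC(=O)c3ccc(O)c(CC=C(C)C)c3O2)cc(O)c1O | target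

**Totals**

Total step count: 12. Longest linear sequence: 9 steps (steps 1, 5, 6, 7, 8, 9, 10, 11, 12).

**Steps most likely to fail**

Step 11 (Proposed new method). The enzyme may fail to bind so large and lipophilic a substrate, or may turn over only one enantiomer of 16. Radical 17 may be reduced before the acyl shift. The final hydrogen-atom transfer may show poor facial selectivity, or free reduced flavin may cause a racemic background reaction. Fallback: from 16 the ring expansion is run as a classical Dowd–Beckwith chain reaction (Bu3SnH added slowly, AIBN, benzene, 80 °C), which should give racemic 2-[3,4-bis(methoxymethoxy)-5-(3-methylbut-2-en-1-yl)phenyl]-7-(methoxymethoxy)-8-(3-methylbut-2-en-1-yl)chroman-4-one F1. This is resolved kinetically by Noyori–Ikariya asymmetric transfer hydrogenation (Cp*RhCl[(R,R)-TsDPEN], HCO2H/Et3N, EtOAc, rt, stopped near half conversion). The (R,R) catalyst is expected to be matched with the (2R)-ketone, which should be reduced to the cis-(2R,4R)-flavan-4-ol F2. The slow-reacting (2S)-ketone is recovered by chromatography as 20, where the route is rejoined.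

Step 9. The ketone 7 may self-condense under the strong base, C2 may be arylated twice, and the enolisable product may be oxidised by air. Fallback with reversed polarity: from 7, enolisation with LiHMDS and chlorination with N-chlorosuccinimide (THF, −78 °C) should give racemic 2-chloro-6-(methoxymethoxy)-7-(3-methylbut-2-en-1-yl)benzofuran-3(2H)-one F3. From 14, bromine–lithium exchange (n-BuLi, THF, −78 °C) and transmetalation with ZnCl2 should give [3,4-bis(methoxymethoxy)-5-(3-methylbut-2-en-1-yl)phenyl]zinc chloride F4. Nickel-catalysed Negishi arylation of the α-halo ketone (NiCl2·glyme, pybox ligand, THF/glyme, −30 °C) joins the two, and the route is rejoined at 15.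

Step 10. The ambident enolate may be alkylated on oxygen, or the iodide formed may be substituted a second time by another enolate. Fallback: from 15, base-catalysed aldol addition to formaldehyde (37% aq. HCHO, cat. KHCO3, THF, rt) should give racemic 2-[3,4-bis(methoxymethoxy)-5-(3-methylbut-2-en-1-yl)phenyl]-2-(hydroxymethyl)-6-(methoxymethoxy)-7-(3-methylbut-2-en-1-yl)benzofuran-3(2H)-one F5. Appel-type iodination of this neopentyl alcohol (I2, PPh3, imidazole, toluene, 80 °C) comes back to the route at 16.

**Further compounds**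

F1 | step 11 | racemic 2-[3,4-bis(methoxymethoxy)-5-(3-methylbut-2-en-1-yl)phenyl]-7-(methoxymethoxy)-8-(3-methylbut-2-en-1-yl)chroman-4-one | CC(C)=CCc1cc(C2CC(=O)c3ccc(OCOC)c(CC=C(C)C)c3O2)cc(OCOC)c1OCOC
F2 | step 11 | (2R,4R)-2-[3,4-bis(methoxymethoxy)-5-(3-methylbut-2-en-1-yl)phenyl]-7-(methoxymethoxy)-8-(3-methylbut-2-en-1-yl)chroman-4-ol | CC(C)=CCc1cc([C@H]2C[C@@H](O)c3ccc(OCOC)c(CC=C(C)C)c3O2)cc(OCOC)c1OCOC
F3 | step 9 | racemic 2-chloro-6-(methoxymethoxy)-7-(3-methylbut-2-en-1-yl)benzofuran-3(2H)-one | COCOc1ccc2C(=O)C(Cl)Oc2c1CC=C(C)C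
F4 | step 9 | [3,4-bis(methoxymethoxy)-5-(3-methylbut-2-en-1-yl)phenyl]zinc chloride | COCOc1cc([Zn]Cl)cc(CC=C(C)C)c1OCOC
F5 | step 10 | racemic 2-[3,4-bis(methoxymethoxy)-5-(3-methylbut-2-en-1-yl)phenyl]-2-(hydroxymethyl)-6-(methoxymethoxy)-7-(3-methylbut-2-en-1-yl)benzofuran-3(2H)-one | COCOc1ccc2C(=O)C(CO)(Oc2c1CC=C(C)C)c1cc(CC=C(C)C)c(OCOC)c(OCOC)c1
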